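**Plan**

- Retrosynthesis: after the methyl ester is cleaved, both rings are cut in one retro-[4+2]. The bonds cut are the ring-fusion bond C3a–C7a and the C4–C5 bond between the two quaternary carbons (indene numbering). The enabling feature is ring B (C3a–C4–C5–C6=C7–C7a), a cyclohexene whose C6=C7 double bond lies opposite these two bonds, with ring A (C1–C2=C3–C3a–C7a) as a three-carbon tether holding a cis alkene.
- This leaves an open-chain (2E,4Z,7E,9E,11E,13E)-hexaenoate with one stereocentre. It is cut at C2=C3 (Wittig), C4=C5 (Still–Gennari), C10–C11 (Negishi coupling), C10–ethyl/C9≡C10 (Corey–Fuchs, hydrozirconation) and C7=C8 (Wittig).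
- Forward: the chain is built first from methyl (R)-3-hydroxy-2-methylpropanoate and cinnamaldehyde. Rings B and A then close together in the cycloaddition, and ester demethylation ends the route.
- Stereochemistry: C1 comes from the hydroxy ester. In the cycloaddition it fixes the face by A(1,3) strain; the alkene geometries and the endo-ester/exo-tether transition state set C3a, C4, C5 and C7a (trans ring fusion).

Key step: step 15

Remark on numbering: open-chain compounds are numbered along their own chain. Chain atoms C2, C3, C4, C5, C6, C7, C8, C9, C10 of 24 become C4, C3a, C3, C2, C1, C7a, C7, C6, C5 of the tetrahydroindene. In SMILES the cyclopentadienyl ligands on zirconium are drawn sigma-bonded.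

**Step 1**
Reactants: 1 methyl (R)-3-hydroxy-2-methylpropanoate
Product: 2 methyl (R)-3-[(tert-butyldimethylsilyl)oxy]-2-methylpropanoate
Conditions: TBSCl, imidazole, CH2Cl2, 0 °C to rt
Reagents that add atoms: tert-butyldimethylsilyl chloride, CC(C)(C)[Si](C)(C)Cl
Why: Imidazole-promoted silylation masks the primary alcohol as a silyl ether that should survive the hydride, organolithium, zirconium, aluminium and palladium reagents of steps 2 to 8, and the stereocentre is not involved.

**Step 2**
Reactants: 2 methyl (R)-3-[(tert-butyldimethylsilyl)oxy]-2-methylpropanoate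
Product: 3 (R)-3-[(tert-butyldimethylsilyl)oxy]-2-methylpropanal
Conditions: iBu2AlH (1.1 equiv), CH2Cl2, −78 °C; then MeOH, aq. potassium sodium tartrate (KNaC4H4O6)
Reagents that add atoms: none
Why: Partial ester reduction by iBu2AlH at −78 °C stops at the aldehyde because the tetrahedral aluminium hemiacetal persists until the quench, and the aldehyde is used at once so that its α-stereocentre does not epimerise.

**Step 3**
Reactants: 3 (R)-3-[(tert-butyldimethylsilyl)oxy]-2-methylpropanal
Product: 4 (2E,4S)-5-[(tert-butyldimethylsilyl)oxy]-2,4-dimethylpent-2-enal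
Conditions: 2-(triphenylphosphoranylidene)propanal, toluene, 90 °C
Reagents that add atoms: 2-(triphenylphosphoranylidene)propanal, CC(C=O)=P(c1ccccc1)(c1ccccc1)c1ccccc1
Why: The Wittig reaction of a stabilised formyl ylide is E-selective and stops after one homologation because the aliphatic aldehyde is far more electrophilic than the α-branched enal formed, and the nearly neutral ylide should leave the α-stereocentre intact.

**Step 4**
Reactants: 4 (2E,4S)-5-[(tert-butyldimethylsilyl)oxy]-2,4-dimethylpent-2-enal
Product: 5 tert-butyl{[(2S,3E)-6,6-dibromo-2,4-dimethylhexa-3,5-dien-1-yl]oxy}dimethylsilane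
Conditions: CBr4, PPh3, CH2Cl2, 0 °C
Reagents that add atoms: carbon tetrabromide, BrC(Br)(Br)Br
Why: Ramirez dibromo-olefination (first stage of the Corey–Fuchs sequence) converts the enal carbonyl into the 1,1-dibromoalkene under non-basic conditions with the ylide made in the flask from PPh3 and CBr4.

**Step 5**
Reactants: 5 tert-butyl{[(2S,3E)-6,6-dibromo-2,4-dimethylhexa-3,5-dien-1-yl]oxy}dimethylsilane
Product: 7 tert-butyl{[(2S,3E)-2,4-dimethyloct-3-en-5-yn-1-yl]oxy}dimethylsilane, via lithium acetylide 6 (not isolated)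
Conditions: nBuLi (2.1 equiv), THF, −78 °C; then EtI (5 equiv), DMPU, −78 °C to rt
Reagents that add atoms: iodoethane, CCI
Why: In the second stage of the Corey–Fuchs sequence, bromine–lithium exchange and Fritsch–Buttenberg–Wiechell rearrangement give the lithium acetylide, whose SN2 ethylation in the presence of DMPU installs the ethyl group that ends on C5 of the target.

**Step 6**
Reactants: 7 tert-butyl{[(2S,3E)-2,4-dimethyloct-3-en-5-yn-1-yl]oxy}dimethylsilane
Product: 9 tert-butyl{[(2S,3E,5E)-6-iodo-2,4-dimethylocta-3,5-dien-1-yl]oxy}dimethylsilane, via alkenylzirconocene chloride 8 (not isolated)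
Conditions: Cp2Zr(H)Cl (1.5 equiv), THF, rt to 45 °C; then I2, 0 °C
Reagents that add atoms: iodine, II
Why: Hydrozirconation is a syn addition that should place zirconium on the less hindered alkyne carbon (the ethyl-bearing one, remote from the branched alkenyl group), and iodinolysis with retention then gives the E-configured 2-iodo-1,3-diene.

**Step 7**
Reactants: 10 (E)-cinnamaldehyde
Product: 11 (E)-but-1-en-3-yn-1-ylbenzene
Conditions: Me3SiCHN2, LiN(iPr)2, THF, −78 °C to rt
Reagents that add atoms: (trimethylsilyl)diazomethane, C[Si](C)(C)C=[N+]=[N-]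
Why: Colvin homologation (addition of lithiated trimethylsilyldiazomethane, Peterson-type elimination, loss of N2 and 1,2-hydrogen shift of the alkylidene carbene) turns the aldehyde into the terminal alkyne without touching the E-styryl alkene.

**Step 8**
Reactants: 11 (E)-but-1-en-3-yn-1-ylbenzene; 9 tert-butyl{[(2S,3E,5E)-6-iodo-2,4-dimethylocta-3,5-dien-1-yl]oxy}dimethylsilane
Product: 14 tert-butyl{[(2S,3E,5E,7E,9E)-6-ethyl-2,4,8-trimethyl-10-phenyldeca-3,5,7,9-tetraen-1-yl]oxy}dimethylsilane, via alkenylalane 12 (not isolated), via alkenylzinc chloride 13 (not isolated)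
Conditions: 11 (1.5 equiv), Me3Al (2 equiv), Cp2ZrCl2 (0.25 equiv), CH2Cl2, 0 °C to rt; volatiles removed; then ZnCl2, 9, Pd(PPh3)4 (5 mol %), THF, rt
Reagents that add atoms: trimethylaluminium, C[Al](C)C
Why: Negishi zirconium-catalysed carboalumination adds methyl and aluminium syn across the terminal alkyne (methyl to the internal carbon), and transmetalation to zinc followed by Pd-catalysed Negishi cross-coupling should join C6 to C7 of the decatetraene with retention of both alkene geometries.

**Step 9**
Reactants: 14 tert-butyl{[(2S,3E,5E,7E,9E)-6-ethyl-2,4,8-trimethyl-10-phenyldeca-3,5,7,9-tetraen-1-yl]oxy}dimethylsilane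
Product: 15 (2S,3E,5E,7E,9E)-6-ethyl-2,4,8-trimethyl-10-phenyldeca-3,5,7,9-tetraen-1-ol
Conditions: Bu4NF, THF, 0 °C to rt
Reagents that add atoms: none
Why: Fluoride-mediated silyl ether cleavage (Si–F bond formation) frees the primary alcohol, and the tetraene carries no fluoride- or base-sensitive group.

**Step 10**
Reactants: 15 (2S,3E,5E,7E,9E)-6-ethyl-2,4,8-trimethyl-10-phenyldeca-3,5,7,9-tetraen-1-ol
Product: 16 (2S,3E,5E,7E,9E)-6-ethyl-2,4,8-trimethyl-10-phenyldeca-3,5,7,9-tetraenal
Conditions: Dess–Martin periodinane, pyridine, CH2Cl2, 0 °C; crude product used at once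
Reagents that add atoms: none
Why: Dess–Martin oxidation under pyridine buffer gives the β,γ-unsaturated aldehyde without acid or strong base, and the crude aldehyde is carried on immediately in the cold because its doubly activated α-hydrogen makes it prone to epimerisation and to conjugation.

**Step 11**
Reactants: 17 methyl 2-[bis(2,2,2-trifluoroethoxy)phosphoryl]acetate
Product: 19 methyl 2-[bis(2,2,2-trifluoroethoxy)phosphoryl]butanoate (racemic), via potassium phosphonate carbanion 18 (not isolated)
Conditions: KOtBu (0.95 equiv), THF, 0 °C; then EtI, 0 °C to rt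
Reagents that add atoms: iodoethane, CCI
Why: C-Alkylation (SN2) of the stabilised phosphonoacetate carbanion gives the α-ethyl Still–Gennari reagent, and keeping the base as the limiting component curbs dialkylation.

**Step 12**
Reactants: 16 (2S,3E,5E,7E,9E)-6-ethyl-2,4,8-trimethyl-10-phenyldeca-3,5,7,9-tetraenal; 19 methyl 2-[bis(2,2,2-trifluoroethoxy)phosphoryl]butanoate
Product: 21 methyl (2Z,4S,5E,7E,9E,11E)-2,8-diethyl-4,6,10-trimethyl-12-phenyldodeca-2,5,7,9,11-pentaenoate, via potassium phosphonate carbanion 20 (not isolated)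
Conditions: 19 (1.3 equiv), KN(SiMe3)2, 18-crown-6, THF, −78 °C; then crude 16, −78 °C
Reagents that add atoms: none
Why: In the Still–Gennari olefination the trifluoroethyl phosphonate with a dissociated potassium counter-ion eliminates under kinetic control from the syn adduct, which should give the Z enoate (ester cis to C4), and fast addition of the weakly basic carbanion at −78 °C should outrun enolisation of the aldehyde.

**Step 13**
Reactants: 21 methyl (2Z,4S,5E,7E,9E,11E)-2,8-diethyl-4,6,10-trimethyl-12-phenyldodeca-2,5,7,9,11-pentaenoate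
Product: 22 (2Z,4S,5E,7E,9E,11E)-2,8-diethyl-4,6,10-trimethyl-12-phenyldodeca-2,5,7,9,11-pentaen-1-ol
Conditions: iBu2AlH (2.5 equiv), CH2Cl2, −78 °C; then aq. potassium sodium tartrate (KNaC4H4O6)
Reagents that add atoms: none
Why: Twofold hydride transfer from iBu2AlH (1,2-reduction of the enoate) gives the allylic alcohol without touching the alkene geometry or the stereocentre.

**Step 14**
Reactants: 22 (2Z,4S,5E,7E,9E,11E)-2,8-diethyl-4,6,10-trimethyl-12-phenyldodeca-2,5,7,9,11-pentaen-1-ol
Product: 23 (2Z,4S,5E,7E,9E,11E)-2,8-diethyl-4,6,10-trimethyl-12-phenyldodeca-2,5,7,9,11-pentaenal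
Conditions: MnO2 (activated, excess), CH2Cl2, rt, dark
Reagents that add atoms: none
Why: Allylic oxidation on the MnO2 surface is selective for the allylic alcohol and runs under neutral conditions, which should preserve the Z geometry of the α-ethyl enal and the adjacent stereocentre.

**Step 15**
Reactants: 23 (2Z,4S,5E,7E,9E,11E)-2,8-diethyl-4,6,10-trimethyl-12-phenyldodeca-2,5,7,9,11-pentaenal
Product: 25 methyl (1R,3aR,4R,5S,7aS)-3,5-diethyl-1,4,7-trimethyl-5-[(1E,3E)-2-methyl-4-phenylbuta-1,3-dien-1-yl]-3a,4,5,7a-tetrahydro-1H-indene-4-carboxylate, via hexaenoate 24 (not isolated)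
Conditions: methyl 2-(triphenylphosphoranylidene)propanoate, BHT, toluene (degassed), 60 °C; then 100 °C
Reagents that add atoms: methyl 2-(triphenylphosphoranylidene)propanoate, COC(=O)C(C)=P(c1ccccc1)(c1ccccc1)c1ccccc1
Why: The stabilised ylide converts the aldehyde of 23 into the (2E)-2-methyl enoate (E-selective Wittig reaction), giving hexaenoate 24, whose 4Z geometry holds the ester-activated C2=C3 dienophile within reach of the C7=C8–C9=C10 diene through the three-atom tether C4=C5–C6. On heating, 24 should undergo a concerted suprafacial thermal [4+2] cycloaddition of normal electron demand (an intramolecular Diels–Alder reaction of the 1,3,8-nonatriene type, as used for other hydrindene polyketides), which forms the ring-fusion bond C3–C7 (C3a–C7a of 25) and the bond C2–C10 (C4–C5 of 25) in one event. Ring B (cyclohexene) is closed by the cycloaddition itself, and ring A (cyclopentene) closes at the same moment as the fused tether ring because the new C3a–C7a bond joins the two ends of the tether. The E dienophile fixes C4 relative to C3a and the 7E,9E diene fixes C5 relative to C7a, the transition state with the ester endo and the tether exo relates the two pairs and gives the trans ring fusion, and the absolute sense comes from the C6 stereocentre of 24 (C1 of 25), whose hydrogen eclipses the diene to avoid A(1,3) strain with the C8 methyl so that the dienophile adds anti to the C6 methyl. The step needs periselectivity, endo selectivity and facial selectivity: only the C2=C3/C7–C10 pairing can give a five-membered tether ring (the 7E alkene forbids the reverse pairing and the remoter dienes would need seven- or nine-membered tether rings), the syn transition state is disfavoured by the clash of the ethyl-bearing C4=C5 alkene with the C8 methyl, and A(1,3) strain fixes the face. A [1,5]-hydrogen shift in the cis-dienoate is expected to need a higher temperature than the cycloaddition.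

**Step 16**
Reactants: 25 methyl (1R,3aR,4R,5S,7aS)-3,5-diethyl-1,4,7-trimethyl-5-[(1E,3E)-2-methyl-4-phenylbuta-1,3-dien-1-yl]-3a,4,5,7a-tetrahydro-1H-indene-4-carboxylate
Product: 26 (1R,3aR,4R,5S,7aS)-3,5-diethyl-1,4,7-trimethyl-5-[(1E,3E)-2-methyl-4-phenylbuta-1,3-dien-1-yl]-3a,4,5,7a-tetrahydro-1H-indene-4-carboxylic acid
Conditions: NaSEt, DMF, 80 °C; then 1 M HCl
Reagents that add atoms: none
Why: SN2 dealkylation by ethanethiolate at the methyl carbon avoids attack at the acyl carbon, which is shielded by the two quaternary centres, and acidification frees the acid; no stereocentre bears an acidic hydrogen.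

**Compound list**

1 | methyl (R)-3-hydroxy-2-methylpropanoate | OC[C@@H](C)C(=O)OC | starting material
2 | methyl (R)-3-[(tert-butyldimethylsilyl)oxy]-2-methylpropanoate | CC(C)(C)[Si](C)(C)OC[C@@H](C)C(=O)OC | intermediate
3 | (R)-3-[(tert-butyldimethylsilyl)oxy]-2-methylpropanal | CC(C)(C)[Si](C)(C)OC[C@@H](C)C=O | intermediate
4 | (2E,4S)-5-[(tert-butyldimethylsilyl)oxy]-2,4-dimethylpent-2-enal | CC(C)(C)[Si](C)(C)OC[C@@H](C)/C=C(\C)C=O | intermediate
5 | tert-butyl{[(2S,3E)-6,6-dibromo-2,4-dimethylhexa-3,5-dien-1-yl]oxy}dimethylsilane | CC(C)(C)[Si](C)(C)OC[C@@H](C)/C=C(\C)C=C(Br)Br | intermediate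
6 | {(3E,5S)-6-[(tert-butyldimethylsilyl)oxy]-3,5-dimethylhex-3-en-1-yn-1-yl}lithium | CC(C)(C)[Si](C)(C)OC[C@@H](C)/C=C(\C)C#C[Li] | intermediate (not isolated)
7 | tert-butyl{[(2S,3E)-2,4-dimethyloct-3-en-5-yn-1-yl]oxy}dimethylsilane | CC(C)(C)[Si](C)(C)OC[C@@H](C)/C=C(\C)C#CCC | intermediate
8 | chlorobis(cyclopentadienyl){(3E,5E,7S)-8-[(tert-butyldimethylsilyl)oxy]-5,7-dimethylocta-3,5-dien-3-yl}zirconium | CC(C)(C)[Si](C)(C)OC[C@@H](C)/C=C(C)/C=C(CC)/[Zr](Cl)(C1C=CC=C1)C1C=CC=C1 | intermediate (not isolated)
9 | tert-butyl{[(2S,3E,5E)-6-iodo-2,4-dimethylocta-3,5-dien-1-yl]oxy}dimethylsilane | CC(C)(C)[Si](C)(C)OC[C@@H](C)/C=C(C)/C=C(/I)CC | intermediate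
10 | (E)-cinnamaldehyde | O=C/C=C/c1ccccc1 | starting material
11 | (E)-but-1-en-3-yn-1-ylbenzene | C#C/C=C/c1ccccc1 | intermediate
12 | dimethyl[(1E,3E)-2-methyl-4-phenylbuta-1,3-dien-1-yl]alumane | C[Al](C)/C=C(\C)/C=C/c1ccccc1 | intermediate (not isolated)
13 | chloro[(1E,3E)-2-methyl-4-phenylbuta-1,3-dien-1-yl]zinc | Cl[Zn]/C=C(\C)/C=C/c1ccccc1 | intermediate (not isolated)
14 | tert-butyl{[(2S,3E,5E,7E,9E)-6-ethyl-2,4,8-trimethyl-10-phenyldeca-3,5,7,9-tetraen-1-yl]oxy}dimethylsilane | CC(C)(C)[Si](C)(C)OC[C@@H](C)/C=C(C)/C=C(CC)/C=C(C)/C=C/c1ccccc1 | intermediate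
15 | (2S,3E,5E,7E,9E)-6-ethyl-2,4,8-trimethyl-10-phenyldeca-3,5,7,9-tetraen-1-ol | OC[C@@H](C)/C=C(C)/C=C(CC)/C=C(C)/C=C/c1ccccc1 | intermediate
16 | (2S,3E,5E,7E,9E)-6-ethyl-2,4,8-trimethyl-10-phenyldeca-3,5,7,9-tetraenal | O=C[C@@H](C)/C=C(C)/C=C(CC)/C=C(C)/C=C/c1ccccc1 | intermediate
17 | methyl 2-[bis(2,2,2-trifluoroethoxy)phosphoryl]acetate | COC(=O)CP(=O)(OCC(F)(F)F)OCC(F)(F)F | starting material
18 | potassium carbanion of methyl 2-[bis(2,2,2-trifluoroethoxy)phosphoryl]acetate | [K+].COC(=O)[CH-]P(=O)(OCC(F)(F)F)OCC(F)(F)F | intermediate (not isolated)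
19 | methyl 2-[bis(2,2,2-trifluoroethoxy)phosphoryl]butanoate (racemic) | CCC(C(=O)OC)P(=O)(OCC(F)(F)F)OCC(F)(F)F | intermediate
20 | potassium carbanion of methyl 2-[bis(2,2,2-trifluoroethoxy)phosphoryl]butanoate | [K+].CC[C-](C(=O)OC)P(=O)(OCC(F)(F)F)OCC(F)(F)F | intermediate (not isolated)
21 | methyl (2Z,4S,5E,7E,9E,11E)-2,8-diethyl-4,6,10-trimethyl-12-phenyldodeca-2,5,7,9,11-pentaenoate | COC(=O)/C(CC)=C\[C@@H](C)/C=C(C)/C=C(CC)/C=C(C)/C=C/c1ccccc1 | intermediate
22 | (2Z,4S,5E,7E,9E,11E)-2,8-diethyl-4,6,10-trimethyl-12-phenyldodeca-2,5,7,9,11-pentaen-1-ol | OC/C(CC)=C\[C@@H](C)/C=C(C)/C=C(CC)/C=C(C)/C=C/c1ccccc1 | intermediate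
23 | (2Z,4S,5E,7E,9E,11E)-2,8-diethyl-4,6,10-trimethyl-12-phenyldodeca-2,5,7,9,11-pentaenal | O=C/C(CC)=C\[C@@H](C)/C=C(C)/C=C(CC)/C=C(C)/C=C/c1ccccc1 | intermediate
24 | methyl (2E,4Z,6S,7E,9E,11E,13E)-4,10-diethyl-2,6,8,12-tetramethyl-14-phenyltetradeca-2,4,7,9,11,13-hexaenoate | COC(=O)/C(C)=C/C(CC)=C\[C@@H](C)/C=C(C)/C=C(CC)/C=C(C)/C=C/c1ccccc1 | intermediate (not isolated)
25 | methyl (1R,3aR,4R,5S,7aS)-3,5-diethyl-1,4,7-trimethyl-5-[(1E,3E)-2-methyl-4-phenylbuta-1,3-dien-1-yl]-3a,4,5,7a-tetrahydro-1H-indene-4-carboxylate | CCC1=C[C@@H](C)[C@@H]2C(C)=C[C@@](/C=C(C)/C=C/c3ccccc3)(CC)[C@](C)(C(=O)OC)[C@@H]12 | intermediate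
26 | (1R,3aR,4R,5S,7aS)-3,5-diethyl-1,4,7-trimethyl-5-[(1E,3E)-2-methyl-4-phenylbuta-1,3-dien-1-yl]-3a,4,5,7a-tetrahydro-1H-indene-4-carboxylic acid | CCC1=C[C@@H](C)[C@@H]2C(C)=C[C@@](/C=C(C)/C=C/c3ccccc3)(CC)[C@](C)(C(=O)O)[C@@H]12 | target

**Step count and risks**

Total step count: 16. Longest linear sequence: 14 steps (steps 1 to 6, 8 to 10 and 12 to 16; steps 7 and 11 are side branches).

The three steps most likely to fail:

Step 15. The ester-activated trisubstituted dienophile may add too slowly to the fully substituted diene terminus. At the temperature then needed, endo selectivity could erode and the [1,5]-hydrogen shift of the cis-dienoate could compete. The fallback sets out from 23 and comes back to the route at 26; it changes the dienophile to an enal and the activation to a Lewis acid at low temperature. Wittig reaction of 23 with 2-(triphenylphosphoranylidene)propanal (toluene, 70 °C) should give the (2E,4Z,6S,7E,9E,11E,13E)-hexaenal F1. Treatment with Me2AlCl (CH2Cl2, −78 to −20 °C) should then promote the same cycloaddition to the tetrahydroindene-4-carbaldehyde F2. Pinnick oxidation (NaClO2, NaH2PO4, 2-methyl-2-butene, tBuOH/H2O) of the hindered aldehyde leads to 26.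

Step 6. Regiocontrol in the hydrozirconation may be poor, with zirconium delivered in part to the alkyne carbon next to the alkenyl group, so that regioisomeric iodides form. The fallback sets out from 5 and comes back at 14; it builds the ethyl-bearing alkene by two successive couplings on the dibromoalkene instead of by alkyne hydrometalation. Pd(DPEphos)Cl2-catalysed Negishi coupling of 5 with the alkenylzinc chloride 13 should replace only the bromine trans to the chain and give the (5Z)-6-bromotetraene F3. Pd(tBu3P)2-catalysed coupling with Et2Zn, which is reported to proceed with retention on 2-bromo-1,3-dienes, then gives 14.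

Step 8. Transmetalation to the hindered dienylpalladium iodide may be slow, with competing methyl transfer from residual methylaluminium species and homocoupling of the alkenyl metal. The fallback sets out from 9 and comes back at 14; it adds the C7–C10 unit stepwise and makes the last bond at the styryl carbon. Sonogashira coupling of 9 with propyne (Pd(PPh3)2Cl2, CuI, Et3N) should give the dienyne F4. Hydrozirconation with Cp2Zr(H)Cl (zirconium to the methyl-bearing carbon) and iodinolysis give the trienyl iodide F5. Suzuki–Miyaura coupling with (E)-2-phenylvinylboronic acid (Pd(PPh3)4, K3PO4, THF/H2O) gives 14.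

**Further compounds**

F1 | step 15 | (2E,4Z,6S,7E,9E,11E,13E)-4,10-diethyl-2,6,8,12-tetramethyl-14-phenyltetradeca-2,4,7,9,11,13-hexaenal | O=C/C(C)=C/C(CC)=C\[C@@H](C)/C=C(C)/C=C(CC)/C=C(C)/C=C/c1ccccc1
F2 | step 15 | (1R,3aR,4R,5S,7aS)-3,5-diethyl-1,4,7-trimethyl-5-[(1E,3E)-2-methyl-4-phenylbuta-1,3-dien-1-yl]-3a,4,5,7a-tetrahydro-1H-indene-4-carbaldehyde | CCC1=C[C@@H](C)[C@@H]2C(C)=C[C@@](/C=C(C)/C=C/c3ccccc3)(CC)[C@](C)(C=O)[C@@H]12
F3 | step 6 | tert-butyl{[(2S,3E,5Z,7E,9E)-6-bromo-2,4,8-trimethyl-10-phenyldeca-3,5,7,9-tetraen-1-yl]oxy}dimethylsilane | CC(C)(C)[Si](C)(C)OC[C@@H](C)/C=C(C)/C=C(Br)/C=C(C)/C=C/c1ccccc1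
F4 | step 8 | tert-butyl{[(2S,3E,5E)-6-ethyl-2,4-dimethylnona-3,5-dien-7-yn-1-yl]oxy}dimethylsilane | CC(C)(C)[Si](C)(C)OC[C@@H](C)/C=C(C)/C=C(CC)/C#CC
F5 | step 8 | tert-butyl{[(2S,3E,5E,7E)-6-ethyl-8-iodo-2,4-dimethylnona-3,5,7-trien-1-yl]oxy}dimethylsilane | CC(C)(C)[Si](C)(C)OC[C@@H](C)/C=C(C)/C=C(CC)/C=C(C)/I
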